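What is slow in both earlier runs is the fall of first product: elm takes minutes over it, cedar tens of seconds.

| flask | starting material | reagent | temperature | remark | time |
|---|---|---|---|---|---|
| elm | 28 mM | 24 mM | 95 °C | run made earlier |  |
| cedar | 44 mM | 24 mM | 128 °C | run made earlier |  |
| Friday's | 20 mM | 24.0 mM | 100 °C |  | 4.0 min |
| Monday's | 20 mM | 24.0 mM | 120 °C |  | 4.0 min |
| Sunday's | 20 mM | 24.0 mM | 140 °C |  | 4.0 min |
| Thursday's | 20 mM | 24.0 mM | 80 °C |  | 4.0 min |

elm run (percent of the starting material charged): time / min: first product / % = 1.33: 17.1; 2.50: 12.9; 4.00: 6.1; 5.00: 5.7

cedar run (percent of the starting material charged): time / s: first product / % = 10.0: 14.7; 25.0: 8.4; 50.0: 3.4; 80.0: 1.4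

(standard deviation of a reading: 1 percentage point)

- a species is counted by the starting material in it: one side product counts as two
- what may be going on: starting material + reagent -> first product + by-product; starting material + reagent -> other mono adduct + by-product; reagent + first product -> double product + by-product; reagent + other mono adduct -> double product + by-product; starting material + first product -> side product

- which flask leads in amount of first product, in percent of the starting material charged ("all alike" within 1.5 percentage points) (Friday's / Monday's / Sunday's / Thursday's / all alike)
- how much first product is there at the end, in percent of the starting material charged: Friday's
- how much first product is there at the end, in percent of the starting material charged: Monday's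
- how much first product is there at the end, in percent of the starting material charged: Sunday's
- how much first product is there at the end, in percent of the starting material charged: Thursday's

The readings fall from the first one on, so I suppose the fast reagent steps are over by then. The reagent is the limiting reagent in both runs, and I take the tail to hold one step: starting material + first product → side product. That step takes one of each, so starting material minus first product, the gap, stays fixed. I guess the gap as the surplus charged, 4.00 mM in elm and 20.0 mM in cedar. This neglects double product minus first product.

With a fixed gap, the logarithm of first product over first product plus gap falls linearly in time, with a slope of gap times a rate constant. Elm gives 0.0441 mM⁻¹ min⁻¹ for this tail constant, the second-order constant of the side step. Hotter cedar gives 0.0901 mM⁻¹ min⁻¹, which is more.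

The new flasks need a starting value, and the reagent balance supplies it. Once the reagent is spent and before side product forms, first product, other mono adduct and twice the double product together equal the reagent charged. I guess that the tail of these flasks starts with a gap near zero. Three times first product plus other mono adduct then equals twice the starting material charged minus the reagent charged, so first product starts at no more than 5.33 mM. With no gap, the reciprocal of first product grows linearly in time at the tail constant. Friday's, near elm in temperature, then ends near 13.7 %. Monday's, near cedar, ends near 9.13 %. The constant rises with temperature, so I expect Thursday's to lead and Sunday's to come last.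

The forecast says Thursday's, with 20 % for Thursday's, 15 % for Friday's, 9 % for Monday's and 5 % for Sunday's, on the ground that “the coolest flask should lead”.

The flasks give 18.7 % for Thursday's, 13.4 % for Friday's, 8.20 % for Monday's and 4.07 % for Sunday's, and Thursday's leads.

    starting material + reagent → first product + by-product (k = 41.0 M⁻¹ s⁻¹, Ea = 58.0 kJ mol⁻¹)
    starting material + reagent → other mono adduct + by-product (k = 25.0 M⁻¹ s⁻¹, Ea = 45.0 kJ mol⁻¹)
    reagent + first product → double product + by-product (k = 52.0 M⁻¹ s⁻¹, Ea = 66.0 kJ mol⁻¹)
    reagent + other mono adduct → double product + by-product (k = 99.0 M⁻¹ s⁻¹, Ea = 37.0 kJ mol⁻¹)
    starting material + first product → side product (k = 0.770 M⁻¹ s⁻¹, Ea = 46.0 kJ mol⁻¹)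
    (constants at 100 °C)

In Friday's the reagent stands at 0 % by 2.00 min, and first product then goes from 17.3 % to 13.4 %, beside a nearly equal amount of starting material. That fall gives 0.0415 mM⁻¹ min⁻¹, against my tail constant of 0.0441 mM⁻¹ min⁻¹. The neighbour of Sunday's charged with 80 mM of starting material, at 140 °C, keeps 46.8 mM of it. Elm's constant, read at 95 °C and so not this flask's own, makes a pseudo-first-order lifetime of 0.485 min, short against the time, and the neighbour's first product stands at 0 %. In Sunday's itself the side step is one part of the loss: without it first product stands at 21.7 %. The main reason there is reagent + first product → double product: without that step Sunday's holds 64.2 % of first product, not 4.07 %.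

All runs are calculated with constants of no real substance, and the scatter is random.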